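(The readings are calculated on assumed constants; noise was put on by code.)

| flask | substrate | solid reagent | remark | time |
|---|---|---|---|---|
| zeta | 0.034 M | 0.090 M | run made earlier |  |
| alpha | 0.075 M | 0.090 M | run made earlier |  |
| eta | 0.050 M | 0.045 M | run made earlier |  |
| flask | 0.050 M | 0.0900 M |  | 10 h |

| run | time / h | substrate / % | target / % |
|---|---|---|---|
| zeta | 0.417 | 71 | 23 |
| zeta | 1.33 | 45 | 55 |
| zeta | 2.50 | 40 | 58 |
| zeta | 3.00 | 34 | 60 |
| zeta | 5.00 | 35 | 60 |
| zeta | 6.00 | 38 | 58 |
| zeta | 8.00 | 35 | 60 |
| alpha | 0.667 | 59 | 34 |
| alpha | 1.00 | 56 | 41 |
| alpha | 1.33 | 50 | 47 |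
| alpha | 2.50 | 47 | 49 |
| alpha | 3.00 | 47 | 47 |
| alpha | 5.00 | 48 | 50 |
| alpha | 8.00 | 48 | 49 |
| eta | 0.667 | 72 | 30 |
| eta | 2.00 | 62 | 37 |
| eta | 4.00 | 62 | 35 |
| eta | 6.00 | 62 | 33 |
| eta | 8.00 | 61 | 34 |

(standard deviation of a reading: 2 percentage points)

- solid reagent is a solid; its amount is given per volume of the solution
- what may be going on: substrate + partner -> target; substrate + 2 partner -> side product; 2 partner -> homo dimer; solid reagent <-> partner; partner -> decomposed reagent
- at the start none of the solid reagent is in solution
- the reaction counts as stopped when no species that holds the substrate changes by six tenths of a point or more over the second half of the time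

1. why nothing more happens at 10 h, or that something still does (for what has run out or reacted, a solid counts together with what of it has only dissolved) (the partner has run out first / it is still moving / all of the substrate has reacted)
2. how much of the substrate has reacted by 10 h
3. how much target there is at 10 h, in percent of the substrate charged
4. how much side product there is at 10 h, in percent of the substrate charged

The books are kept on the solid reagent, counted together with the partner it releases, and not on the substrate. In the zeta run, 0.090 M of solid met 0.034 M of substrate, yet substrate stood at 34% at 3.00 h and 35% at 8.00 h. So the partner is read as the limiting reagent, and the ledger needs a second outlet.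

The credit is the charge. The first debit is one partner per substrate reacted, which in the alpha run comes to 0.0390 M of 0.090 M. The second debit is the remainder, 0.0510 M, booked to homo dimer, decomposed reagent and the extra partner in side product.

Substrate is taken to react in step with its own level, and on that assumption the two debits are compared through a logarithm. The logarithm of [substrate] at the start over [substrate] at the end, divided by the second debit, reads 15.5 M⁻¹ in zeta, 14.4 M⁻¹ in alpha and 19.4 M⁻¹ in eta, which has half the charge. Zeta and alpha have the flask's charge of solid, so their mean, 14.9 M⁻¹, is carried as the competition number.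

My reckoning closes the flask's books by trial, starting from the mean of what zeta and alpha left, 41.5%. That gives 40.4% left, then 40.7%. With the target share of reacted substrate read from zeta and alpha, 93.3%, this gives 55.3% target and, with the rest of the reacted substrate read as side product, 3.97% side product.

The forecast says the partner has run out first, with 60% reacted, 55.5% target and 4% side product: “the partner has been used up, mostly wasted on dimer or decomposition”. Its conversion stands 0.72 percentage points above mine.

The flask gives: the partner has run out first, with 59.9% reacted, 55.8% target and 4.18% side product.

    substrate + partner → target (k = 0.00840 M⁻¹ s⁻¹)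
    substrate + 2 partner → side product (k = 0.0300 M⁻² s⁻¹)
    2 partner → homo dimer (k = 0.0130 M⁻¹ s⁻¹)
    solid reagent ⇌ partner, rate k4*(cs4 - [partner]) while solid is left; crystals form when [partner] > cs4 (solubility = 48.0 mM, k = 0.00190 s⁻¹)
    partner → decomposed reagent (k = 7.20 × 10⁻⁵ s⁻¹)

At 10.0 h the flask holds 1.72 × 10⁻⁶ M partner and 0% solid reagent, and its own books read a competition number of 15.2 M⁻¹. For the neighbouring flask with 0.22 M of solid reagent, 14.9 M⁻¹ first leaves 7.91% substrate, then 7.45%. That neighbouring flask holds 10% of its substrate at 10.0 h, so its books read 12.9 M⁻¹, lower than the carried number.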